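All runs are simulated for an exercise, noise included.

3 questions stand on green and ochre, and I answer them by counting what partner turns into target.

| flask | substrate | partner | protic impurity | remark | time |
|---|---|---|---|---|---|
| midnight | 0.90 M | 0.84 M | 0.080 M | run made earlier |  |
| winter | 1.4 M | 0.84 M | 0.080 M | run made earlier |  |
| autumn | 2.8 M | 0.84 M | 0.080 M | run made earlier |  |
| green | 3.0 M | 0.840 M | 0.0800 M |  | 30 h |
| ochre | 0.80 M | 0.840 M | 0.0800 M |  | 20 h |

| midnight: time / h | midnight: target / % | winter: time / h | winter: target / % | autumn: time / h | autumn: target / % |
|---|---|---|---|---|---|
| 4.00 | 38 | 1.50 | 21 | 1.50 | 17 |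
| 8.00 | 47 | 3.00 | 30 | 3.00 | 21 |
| 12.0 | 49 | 6.00 | 35 | 6.00 | 27 |
| 15.0 | 58 | 10.0 | 41 | 10.0 | 25 |
| 20.0 | 61 | 20.0 | 45 | 20.0 | 25 |

(readings scatter by 2 percentage points)

- the numbers in the tables scatter with a standard deviation of 2 percentage points

- which of the two ends with the higher amount of target, in percent of the substrate charged ("neither" if they lie within 2 percentage points) (green / ochre / neither)
- target at the end, in percent of the substrate charged, green
- target at the end, in percent of the substrate charged, ochre

The autumn run reads 27%, 25% and 25% at 6.00 h, 10.0 h and 20.0 h, which is flat within a scatter of 2 points. Their mean, as a concentration of target over the partner charged, gives 85.6%. I call this the partner yield, the target held at the plateau per partner charged.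

Green charges more substrate than partner, so I treat partner as the limiting reagent, and the partner yield puts green's level at 24.0%. The first autumn reading, taken as an approach to that plateau, gives a pseudo-first-order constant of 0.724 /h, and scaling by substrate makes it 0.776 /h in green. So I reckon that green starts at 0.557 M/h of target, reaches half its level at 0.894 h, and bends at about 2.68 h, where I put it at 21.0%. Its 30 h hold 33.6 such half-lives, so I commit to green at its level.

For ochre, with 0.80 M of substrate against 0.840 M of partner, the partner yield reckons 89.9%. For the midnight run, with the same partner, it reckons 79.9%, and that run reads 61% at 20.0 h, the time of ochre. I take that reading for ochre, which puts ochre above green.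

The forecast names ochre, with green at 24.5% and ochre at 61%, and opens with “The plateau in the autumn run is the key clue”.

The simulation gives ochre, with green at 23.3% and ochre at 63.7%.

    target ⇌ isomer of the product (K = 0.160, k = 0.00210 /min)
    partner + protic impurity → quenched reagent (k = 0.00210 /M/min)
    substrate + partner ⇌ target (K = 22.0 /M, k = 0.00380 /M/min)

Green's own partner yield comes to 83.1%, and its partner stands at 1.70% of its charge at 30.0 h. Taking away the difference in concentration of substrate against ochre moves green from 23.3% to 66.5%, so that difference may be called the main reason for the gap between green and ochre. On a neighbour of green charged with 2.1 M of partner, the partner yield reckons 59.9%. That flask gives 56.9%, still less than ochre's 63.7%.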